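Remark on the chemistry: target 21 has no stereocentre, and ring E is a symmetrical 2,4,6-trihydroxyphenyl group, so the D5–E1 axes give no isomers and no configuration has to be set. Compounds 3 and 16 are taken as purchasable benzyl ethers.

## The problem

Target 21 is an achiral nonadecaphenol built from eight benzene rings. Ring B carries three contiguous aryloxy groups (ring A on B2, rings C and C' on B1 and B3) and a hydroxyl on B5, and each of rings C and C' is linked through its C4 oxygen to D1 of a D–E biaryl. With no stereocentre and no isomerism about the biaryl axes, every selectivity question is regiochemical or steric. The hardest bonds are the B1–O–C1 and B3–O–C1' ethers: C1 lies between the C2 and C6 oxygens and B1/B3 next to the B2 aryloxy group, so each is a tri-ortho-substituted diaryl ether, and two of them flank B2. A second hindered ether joins the C4 oxygen to D1, which sits between the D2 and D6 oxygens, the D5–E1 bond is a tetra-ortho-oxygenated biaryl, and within each ring C the C4 oxygen must be told apart from the C2 and C6 oxygens. All nineteen hydroxyls sit on phloroglucinol-type rings that oxidise in air under base, C-alkylate easily and do not tolerate peracids or hot Lewis acids, so one kind of protecting group that leaves under neutral conditions is needed. The enabling feature is the oxygen pattern of rings C and C': C1 bears the ether oxygen and C2, C4 and C6 bear hydroxyls in a 1,3,5-relationship, so C1 with C2 and C6 maps onto an O-aryl malonate and C3–C4–C5 onto a 3-oxopentanedioate. Each ring can then be closed through the C2–C3 and C5–C6 bonds after the hindered ether already exists as an ordinary alkyl aryl ether.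

## Retrosynthesis

**21 from 20.** All nineteen O–H bonds are traced back to benzyl ethers in 20. Benzyl is preferred to methyl because a single neutral hydrogenolysis then ends the synthesis, whereas nineteen Lewis-acid demethylations on this oxidation-prone skeleton would be the weakest step of any route. The forward reaction only has to cleave benzyl–oxygen bonds and leave diaryl ethers and biaryls alone.

**20 from 15 and two molecules of 19.** Both C4–O–D1 bonds are cut, with the oxygen kept on ring C. This polarity follows from the ring synthesis, which delivers C4 as a hydroxyl. It is also convergent: the complete D–E unit arrives in one piece, and no tetra-ortho biaryl bond has to be made on a large intermediate. Bis-phenol 15 has only these two free hydroxyls, both flanked by hydrogens. The forward step is a twofold copper-mediated etherification with an aryl iodide that has two ortho benzyloxy groups.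

**19 from 18, 17 and 16.** Ring D of 19 is a ring of the symmetrical hexa-O-benzyl biphenyl 18 with one hydrogen replaced. All four ring hydrogens of 18 are equivalent, so iodination needs control of degree only, not of position. Cutting the D5–E1 bond of 18 gives two identical halves, so a homocoupling of two molecules of 17 suffices and no cross-coupling selectivity arises. Iodide 17 is one iodination from the commercial triether 16.

**15 from 14, 13 and 12.** The four benzyl ethers at C2, C6, C2' and C6' and the free C4 hydroxyls are traced back to hexaol 12 through the bis-silyl ether 13 and its tetrabenzyl ether 14. The C4 hydroxyl is the only one in each ring with two ortho hydrogens, so a bulky silyl group is placed there first, the other four are benzylated, and the silyl group is removed. This costs three steps and is the price of forming all three ring C hydroxyls in one operation.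

**12 from 10.** The four C3/C5 hydrogens of 12 replace methoxycarbonyl groups in 10, lost through tetraacid 11. These esters are what make the ring-forming enolates accessible, and 2,4,6-trihydroxybenzoic acids decarboxylate readily, so the activating groups disappear in one operation.

**10 from 7 and two molecules of 8.** In each of rings C and C' the C2–C3 and C5–C6 bonds are cut, four bonds and two rings in all, via the open-chain adduct 9. This is preferred to cutting the B–O–C1 ethers because no coupling at a di-ortho-substituted carbon is needed: the ether oxygens are already attached to the malonate carbons of 7. The precursors are the bis(aryloxymalonate) 7 and the commodity ketodiester 8, one molecule of 8 for each malonate arm. The forward reaction must close through carbon and not through oxygen, and cross-condensation must outrun self-condensation of 8.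

**7 from 5 and two molecules of 6.** The two O–CH bonds are cut to resorcinol 5 and chloromalonate 6. This simple phenol alkylation replaces what would otherwise be two hindered diaryl ether couplings.

**5 from 4, and 4 from 2 and 3, and 2 from 1.** The B1 and B3 hydroxyls of 5 are traced to the bromines of 4 by a hydroxylation. The B2–O–ring A bond of 4 is cut to the 2,6-dibromophenol 2 and boronic acid 3. An oxidative copper coupling at room temperature tolerates the two ortho bromines, and this cut gives ring B with all four oxygens correctly differentiated in two steps from the hydroquinone monoether 1. A nucleophilic aromatic substitution on an aldehyde-activated aryl fluoride followed by formyl-to-hydroxyl oxidation was considered for the same ring. It was set aside because it is longer and because the aryl migration on a dibrominated ring is uncertain.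

## Roads not taken

**Alternative 1:** The cut lies inside ring E. The E1–E2 and E5–E6 bonds are formed in a Danheiser benzannulation: cyclobutenone A3 opens thermally to a vinylketene, adds to the ring D siloxyalkyne A2, and electrocyclic opening and closure give the biaryl phenol A1.
- Merits: the tetra-ortho-substituted D5–E1 bond is never made by coupling. Ring D arrives with a single benzyl ether among methyl ethers at D1, an unambiguous handle for the later ether bond. In this respect it is better than the chosen plan, which accepts a statistical monoiodination of 18 in step 12. Against that the chosen plan sets a three-step access to 19 from a commercial triether, with 18 recoverable.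
- Weak points: ring E of 21 is symmetrical with three like hydroxyls, so the three differentiated oxygens of A1 buy nothing. A2 needs a pentasubstituted arene and an ynol silyl ether, several steps each. The methyl and ethyl ethers force a Lewis-acid dealkylation at the end.
- Comparison: it spends its key step on the part of 21 that symmetry makes easy and leaves the B–O–C ethers untouched. It would still need a sequence like steps 1–9, so the total would be longer.

**Alternative 2:** The cut removes the carbon–oxygen bonds at B5, E4 and E4' and returns to the trideoxy hexadecamethyl ether A5. Forward, threefold iridium-catalysed C–H borylation and oxidation would give A4.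
- Merits: borylation is sterically governed, and B5, E4 and E4' are the only ring positions of A5 with hydrogen on both neighbouring carbons, so site selectivity should be high. The building blocks are simpler (2,6-dialkoxyphenyl units, a ring B without the B5 oxygen), and here it is at least as good as the chosen plan.
- Weak points: A5 still contains every hindered diaryl ether and both tetra-ortho biaryls, which is the real problem and is left to conventional couplings. Three borylations must go to completion on one large molecule. The catalyst would also attack benzyl groups, so methyl ethers are forced, and with them a sixteen-fold Lewis-acid demethylation of A4 at the end.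
- Comparison: the chosen plan makes the two most hindered ethers by alkylation and ring synthesis and ends with a hydrogenolysis; it pays with a protecting group at B5 from step 1 on.

**Alternative 3:** The cut is at C2–O and C6–O of both rings C. Tetraaldehyde A7 is oxidised with a peracid (Dakin, by Baeyer–Villiger aryl migration) and the formates are methanolysed to tetraol A6.
- Merits: the B–O–C1 ethers would come from substitution of the aryl fluoride A8, whose fluorine is flanked by two formyl groups, by the resorcinol A9 (the trimethyl analogue of 5), probably the most reliable way to make such ethers. The C4 oxygen is a silyl ether from the start, so the para/flanking differentiation is built in. The chosen plan has to achieve this by a sterically controlled silylation (step 7). On both counts Alternative 3 is equal or better.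
- Weak points: four aryl migrations are needed on rings that each carry a second formyl or formyloxy group and whose only donor is an aryloxy oxygen twisted between two ortho substituents, so hydride migration to carboxylic acids competes. A peracid acts in the presence of the electron-rich ring A and of the resorcinol rings as they are unveiled. The silyl ethers must survive basic methanolysis, and A8 needs its own multi-step synthesis.
- Comparison: step counts are similar. Against the built-in differentiation the chosen plan sets commodity three-carbon building blocks, a ring formation that ends in a thermodynamic sink, and no oxidant after step 2.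

Key step: step 5

## Route

Step 1
Reactants: 1 4-(benzyloxy)phenol
Product: 2 4-(benzyloxy)-2,6-dibromophenol
Conditions: NBS (2.1 equiv), i-Pr2NH (cat.), CH2Cl2, 0 °C to rt
Reagents that add atoms: N-bromosuccinimide, O=C1CCC(=O)N1Br
Why: Electrophilic aromatic bromination; the free hydroxyl is the strongest director and its para position is blocked, so both bromines should enter ortho to it, and the amine-catalysed NBS protocol is a standard route to 2,6-dibromophenols that avoids oxidising the hydroquinone monoether.

Step 2
Reactants: 2 4-(benzyloxy)-2,6-dibromophenol; 3 [3,5-bis(benzyloxy)phenyl]boronic acid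
Product: 4 5-(benzyloxy)-2-[3,5-bis(benzyloxy)phenoxy]-1,3-dibromobenzene
Conditions: 3 (2.5 equiv), Cu(OAc)2 (1.0 equiv), pyridine, 4 Å MS, CH2Cl2, air, rt
Reagents that add atoms: none
Why: Chan–Lam O-arylation; this oxidative coupling is established for 2,6-dihalophenols, leaves carbon–bromine bonds untouched at room temperature, and places ring A on the oxygen that becomes the B2 ether.

Step 3
Reactants: 4 5-(benzyloxy)-2-[3,5-bis(benzyloxy)phenoxy]-1,3-dibromobenzene
Product: 5 5-(benzyloxy)-2-[3,5-bis(benzyloxy)phenoxy]benzene-1,3-diol
Conditions: Pd2(dba)3 (cat.), tBuXPhos, KOH, 1,4-dioxane/H2O, 100 °C; then aq HCl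
Reagents that add atoms: potassium hydroxide, [K+].[OH-]
Why: Pd-catalysed hydroxylation of aryl bromides with hydroxide, run twice on the same ring; the bulky biarylphosphine favours carbon–oxygen reductive elimination and suppresses diaryl ether formation, and benzyl and diaryl ethers are inert to aqueous KOH.

Step 4
Reactants: 5 5-(benzyloxy)-2-[3,5-bis(benzyloxy)phenoxy]benzene-1,3-diol; 6 dimethyl chloromalonate
Product: 7 tetramethyl 2,2'-{[5-(benzyloxy)-2-[3,5-bis(benzyloxy)phenoxy]-1,3-phenylene]bis(oxy)}dipropanedioate
Conditions: 6 (2.4 equiv), K2CO3, acetone, reflux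
Reagents that add atoms: none
Why: Williamson-type O-alkylation of the two phenoxides by the doubly activated chloride, the standard entry to aryloxymalonates; the B1 and B3 ether oxygens are thereby bound to the sp3 carbons that become C1 and C1'.

Step 5
Reactants: 7 tetramethyl 2,2'-{[5-(benzyloxy)-2-[3,5-bis(benzyloxy)phenoxy]-1,3-phenylene]bis(oxy)}dipropanedioate; 8 dimethyl 3-oxopentanedioate (two molecules, one for each malonate arm)
Product: 10 tetramethyl 5,5'-{[5-(benzyloxy)-2-[3,5-bis(benzyloxy)phenoxy]-1,3-phenylene]bis(oxy)}bis(2,4,6-trihydroxybenzene-1,3-dicarboxylate), via open-chain twofold C-acylation adduct 9 (not isolated)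
Conditions: 8 (6 equiv), NaOMe (excess), MeOH then toluene, 110 °C, slow addition of 8 with removal of MeOH; then aq HCl
Reagents that add atoms: second molecule of dimethyl 3-oxopentanedioate 8, COC(=O)CC(=O)CC(=O)OC
Why: NaOMe turns 8 into its stabilised enolate, and one molecule of 8 acylates one ester carbonyl of each malonate arm of 7 with loss of methoxide (intermolecular Claisen condensation), so that two molecules of 8 are consumed and the open-chain adduct 9 results. In each arm the remaining methylene of the ketodiester unit is then enolised and attacks the second malonate ester carbonyl in a 6-exo-trig Claisen closure, once to form ring C and once to form ring C', and the cyclohexanetriones tautomerise to the aromatic triols. The products are held as sodium phenoxides, a thermodynamic sink that draws the reversible acylations forward even though both partners are largely enolised. The closest known reaction type is the alkoxide-mediated condensation of dialkyl malonates with dialkyl 3-oxopentanedioates to 2,4,6-trihydroxybenzene-1,3-dicarboxylates, and aryloxymalonates are established electrophiles in NaOMe cyclocondensations with other 1,3-dinucleophiles. No stereocentre is formed; the enolisable stereocentres of 9 disappear on aromatisation. The step needs carbon–carbon and not carbon–oxygen ring closure: the competing 6-exo-trig attack of an enolate oxygen would give a 4-hydroxypyran-2-one, but excess methoxide reopens this lactone and lets it re-close through carbon, so the carbocycle is the equilibrium product. It also needs cross-condensation to outrun self-condensation of 8, which is addressed by slow addition of an excess of 8 and by distilling off methanol; benzyl and diaryl ethers are inert to methoxide and the all-methyl esters cannot scramble.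

Step 6
Reactants: 10 tetramethyl 5,5'-{[5-(benzyloxy)-2-[3,5-bis(benzyloxy)phenoxy]-1,3-phenylene]bis(oxy)}bis(2,4,6-trihydroxybenzene-1,3-dicarboxylate)
Product: 12 2,2'-{[5-(benzyloxy)-2-[3,5-bis(benzyloxy)phenoxy]-1,3-phenylene]bis(oxy)}bis(benzene-1,3,5-triol), via tetracarboxylic acid 11 (not isolated)
Conditions: aq NaOH, 1,4-dioxane, 100 °C, Ar; then HCl to pH 1, 70 °C
Reagents that add atoms: none
Why: Ester hydrolysis followed by fourfold decarboxylation of 2,4,6-trihydroxybenzoic acids, which lose CO2 readily through their keto tautomers; benzyl and diaryl ethers are stable, and exclusion of air protects the phloroglucinol rings.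

Step 7
Reactants: 12 2,2'-{[5-(benzyloxy)-2-[3,5-bis(benzyloxy)phenoxy]-1,3-phenylene]bis(oxy)}bis(benzene-1,3,5-triol)
Product: 13 2,2'-{[5-(benzyloxy)-2-[3,5-bis(benzyloxy)phenoxy]-1,3-phenylene]bis(oxy)}bis{5-[(triisopropylsilyl)oxy]benzene-1,3-diol}
Conditions: TIPSCl (2.1 equiv), imidazole, DMF, −20 to 0 °C
Reagents that add atoms: triisopropylsilyl chloride, CC(C)[Si](Cl)(C(C)C)C(C)C
Why: Sterically controlled silylation; in each ring the C4 hydroxyl has two ortho hydrogens whereas the C2 and C6 hydroxyls lie against the congested triaryloxy core of ring B, so the bulky silyl chloride should react at the two para oxygens first.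

Step 8
Reactants: 13 2,2'-{[5-(benzyloxy)-2-[3,5-bis(benzyloxy)phenoxy]-1,3-phenylene]bis(oxy)}bis{5-[(triisopropylsilyl)oxy]benzene-1,3-diol}
Product: 14 ring A–B tribenzyl core bearing two 2,6-bis(benzyloxy)-4-[(triisopropylsilyl)oxy]phenoxy rings on B1 and B3
Conditions: BnBr, K2CO3, DMF, rt
Reagents that add atoms: benzyl bromide, BrCc1ccccc1
Why: Williamson benzylation of the four remaining phenols; aryl triisopropylsilyl ethers tolerate K2CO3 in an aprotic solvent, and the meta-disposed oxygens cannot exchange silicon intramolecularly.

Step 9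
Reactants: 14 ring A–B tribenzyl core bearing two 2,6-bis(benzyloxy)-4-[(triisopropylsilyl)oxy]phenoxy rings
Product: 15 4,4'-{[5-(benzyloxy)-2-[3,5-bis(benzyloxy)phenoxy]-1,3-phenylene]bis(oxy)}bis[3,5-bis(benzyloxy)phenol]
Conditions: TBAF, THF, 0 °C; aq NH4Cl
Reagents that add atoms: none
Why: Fluoride-induced desilylation releases the two C4 phenols and leaves every benzyl and diaryl ether untouched.

Step 10
Reactants: 16 1,3,5-tris(benzyloxy)benzene
Product: 17 1,3,5-tris(benzyloxy)-2-iodobenzene
Conditions: NIS (1.0 equiv), MeCN, 0 °C
Reagents that add atoms: N-iodosuccinimide, O=C1CCC(=O)N1I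
Why: Electrophilic iodination of a phloroglucinol triether; the three ring positions are equivalent and the first iodine retards further substitution, so the monoiodide should dominate.

Step 11
Reactants: 17 1,3,5-tris(benzyloxy)-2-iodobenzene (two molecules)
Product: 18 2,2',4,4',6,6'-hexakis(benzyloxy)-1,1'-biphenyl
Conditions: Cu powder (activated, excess), DMF, 150 °C
Reagents that add atoms: second molecule of 1,3,5-tris(benzyloxy)-2-iodobenzene 17, Ic1c(OCc2ccccc2)cc(OCc2ccccc2)cc1OCc1ccccc1
Why: Classical Ullmann biaryl homocoupling in which two molecules of 17 are joined at their iodine-bearing carbons and both iodines leave as CuI, the standard route to 2,2',6,6'-tetraalkoxybiphenyls from 2-iodoresorcinol ethers; the D5–E1 bond joins two identical halves, so no cross-selectivity is required.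

Step 12
Reactants: 18 2,2',4,4',6,6'-hexakis(benzyloxy)-1,1'-biphenyl
Product: 19 2,2',4,4',6,6'-hexakis(benzyloxy)-3-iodo-1,1'-biphenyl
Conditions: NIS (0.9 equiv), CH2Cl2/MeCN, 0 °C
Reagents that add atoms: N-iodosuccinimide, O=C1CCC(=O)N1I
Why: Electrophilic iodination; the four ring hydrogens of 18 are equivalent, so only the degree of iodination has to be controlled, which is done with a deficit of NIS and recovery of unreacted 18.

Step 13
Reactants: 15 4,4'-{[5-(benzyloxy)-2-[3,5-bis(benzyloxy)phenoxy]-1,3-phenylene]bis(oxy)}bis[3,5-bis(benzyloxy)phenol]; 19 2,2',4,4',6,6'-hexakis(benzyloxy)-3-iodo-1,1'-biphenyl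
Product: 20 nonadeca-O-benzyl ether of the target
Conditions: 19 (3 equiv), CuI, 2,2,6,6-tetramethylheptane-3,5-dione, Cs2CO3, NMP, 120 °C
Reagents that add atoms: none
Why: Ligand-accelerated Ullmann diaryl ether synthesis, run at both phenols; the C4 and C4' phenoxides are unhindered and the only free hydroxyls, and diketone-ligated copper phenoxides are the systems used for electron-rich, ortho-substituted aryl halides.

Step 14
Reactants: 20 nonadeca-O-benzyl ether of the target
Product: 21 CNP0227063.0
Conditions: H2 (1 atm), Pd/C, THF/MeOH, rt; filtration and concentration under Ar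
Reagents that add atoms: none
Why: Hydrogenolysis of all nineteen benzyl ethers under neutral conditions; diaryl ethers and biaryl bonds are inert, and nothing acidic, basic or oxidising touches the free polyphenol.

## Compound list

1 | 4-(benzyloxy)phenol | Oc1ccc(OCc2ccccc2)cc1 | starting material
2 | 4-(benzyloxy)-2,6-dibromophenol | Oc1c(Br)cc(OCc2ccccc2)cc1Br | intermediate
3 | [3,5-bis(benzyloxy)phenyl]boronic acid | OB(O)c1cc(OCc2ccccc2)cc(OCc2ccccc2)c1 | starting material
4 | 5-(benzyloxy)-2-[3,5-bis(benzyloxy)phenoxy]-1,3-dibromobenzene | Brc1cc(OCc2ccccc2)cc(Br)c1Oc1cc(OCc2ccccc2)cc(OCc2ccccc2)c1 | intermediate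
5 | 5-(benzyloxy)-2-[3,5-bis(benzyloxy)phenoxy]benzene-1,3-diol | Oc1cc(OCc2ccccc2)cc(O)c1Oc1cc(OCc2ccccc2)cc(OCc2ccccc2)c1 | intermediate
6 | dimethyl chloromalonate (dimethyl 2-chloropropanedioate) | COC(=O)C(Cl)C(=O)OC | starting material
7 | tetramethyl 2,2'-{[5-(benzyloxy)-2-[3,5-bis(benzyloxy)phenoxy]-1,3-phenylene]bis(oxy)}dipropanedioate (ring B bis(aryloxymalonate)) | COC(=O)C(Oc1cc(OCc2ccccc2)cc(OC(C(=O)OC)C(=O)OC)c1Oc1cc(OCc2ccccc2)cc(OCc2ccccc2)c1)C(=O)OC | intermediate
8 | dimethyl 3-oxopentanedioate | COC(=O)CC(=O)CC(=O)OC | starting material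
9 | open-chain twofold C-acylation adduct (each arm ArO–CH(CO2Me)–CO–CH(CO2Me)–CO–CH2–CO2Me; enolisable centres undefined) | COC(=O)CC(=O)C(C(=O)OC)C(=O)C(C(=O)OC)Oc1cc(OCc2ccccc2)cc(OC(C(=O)OC)C(=O)C(C(=O)OC)C(=O)CC(=O)OC)c1Oc1cc(OCc2ccccc2)cc(OCc2ccccc2)c1 | intermediate (not isolated)
10 | tetramethyl 5,5'-{[5-(benzyloxy)-2-[3,5-bis(benzyloxy)phenoxy]-1,3-phenylene]bis(oxy)}bis(2,4,6-trihydroxybenzene-1,3-dicarboxylate) | COC(=O)c1c(O)c(C(=O)OC)c(O)c(Oc2cc(OCc3ccccc3)cc(Oc3c(O)c(C(=O)OC)c(O)c(C(=O)OC)c3O)c2Oc2cc(OCc3ccccc3)cc(OCc3ccccc3)c2)c1O | intermediate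
11 | 5,5'-{[5-(benzyloxy)-2-[3,5-bis(benzyloxy)phenoxy]-1,3-phenylene]bis(oxy)}bis(2,4,6-trihydroxybenzene-1,3-dicarboxylic acid) | OC(=O)c1c(O)c(C(=O)O)c(O)c(Oc2cc(OCc3ccccc3)cc(Oc3c(O)c(C(=O)O)c(O)c(C(=O)O)c3O)c2Oc2cc(OCc3ccccc3)cc(OCc3ccccc3)c2)c1O | intermediate (not isolated)
12 | 2,2'-{[5-(benzyloxy)-2-[3,5-bis(benzyloxy)phenoxy]-1,3-phenylene]bis(oxy)}bis(benzene-1,3,5-triol) | Oc1cc(O)c(Oc2cc(OCc3ccccc3)cc(Oc3c(O)cc(O)cc3O)c2Oc2cc(OCc3ccccc3)cc(OCc3ccccc3)c2)c(O)c1 | intermediate
13 | 2,2'-{[5-(benzyloxy)-2-[3,5-bis(benzyloxy)phenoxy]-1,3-phenylene]bis(oxy)}bis{5-[(triisopropylsilyl)oxy]benzene-1,3-diol} | CC(C)[Si](C(C)C)(C(C)C)Oc1cc(O)c(Oc2cc(OCc3ccccc3)cc(Oc3c(O)cc(O[Si](C(C)C)(C(C)C)C(C)C)cc3O)c2Oc2cc(OCc3ccccc3)cc(OCc3ccccc3)c2)c(O)c1 | intermediate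
14 | ring A–B tribenzyl core bearing two 2,6-bis(benzyloxy)-4-[(triisopropylsilyl)oxy]phenoxy rings on B1 and B3 | CC(C)[Si](C(C)C)(C(C)C)Oc1cc(OCc2ccccc2)c(Oc2cc(OCc3ccccc3)cc(Oc3c(OCc4ccccc4)cc(O[Si](C(C)C)(C(C)C)C(C)C)cc3OCc3ccccc3)c2Oc2cc(OCc3ccccc3)cc(OCc3ccccc3)c2)c(OCc2ccccc2)c1 | intermediate
15 | 4,4'-{[5-(benzyloxy)-2-[3,5-bis(benzyloxy)phenoxy]-1,3-phenylene]bis(oxy)}bis[3,5-bis(benzyloxy)phenol] | Oc1cc(OCc2ccccc2)c(Oc2cc(OCc3ccccc3)cc(Oc3c(OCc4ccccc4)cc(O)cc3OCc3ccccc3)c2Oc2cc(OCc3ccccc3)cc(OCc3ccccc3)c2)c(OCc2ccccc2)c1 | intermediate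
16 | 1,3,5-tris(benzyloxy)benzene | c1ccc(COc2cc(OCc3ccccc3)cc(OCc3ccccc3)c2)cc1 | starting material
17 | 1,3,5-tris(benzyloxy)-2-iodobenzene | Ic1c(OCc2ccccc2)cc(OCc2ccccc2)cc1OCc1ccccc1 | intermediate
18 | 2,2',4,4',6,6'-hexakis(benzyloxy)-1,1'-biphenyl | C(Oc1cc(OCc2ccccc2)c(-c2c(OCc3ccccc3)cc(OCc3ccccc3)cc2OCc2ccccc2)c(OCc2ccccc2)c1)c1ccccc1 | intermediate
19 | 2,2',4,4',6,6'-hexakis(benzyloxy)-3-iodo-1,1'-biphenyl | Ic1c(OCc2ccccc2)cc(OCc2ccccc2)c(-c2c(OCc3ccccc3)cc(OCc3ccccc3)cc2OCc2ccccc2)c1OCc1ccccc1 | intermediate
20 | nonadeca-O-benzyl ether of the target | c6ccccc6COc1cc(OCc6ccccc6)cc(Oc2c(Oc3c(OCc6ccccc6)cc(Oc4c(OCc6ccccc6)cc(OCc6ccccc6)c(-c5c(OCc6ccccc6)cc(OCc6ccccc6)cc5OCc6ccccc6)c4OCc6ccccc6)cc3OCc6ccccc6)cc(OCc6ccccc6)cc2Oc2c(OCc6ccccc6)cc(Oc3c(OCc6ccccc6)cc(OCc6ccccc6)c(-c4c(OCc6ccccc6)cc(OCc6ccccc6)cc4OCc6ccccc6)c3OCc6ccccc6)cc2OCc6ccccc6)c1 | intermediate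
21 | CNP0227063.0 | Oc1cc(O)cc(Oc2c(Oc3c(O)cc(Oc4c(O)cc(O)c(-c5c(O)cc(O)cc5O)c4O)cc3O)cc(O)cc2Oc2c(O)cc(Oc3c(O)cc(O)c(-c4c(O)cc(O)cc4O)c3O)cc2O)c1 | target

## Step count and least certain steps

Total step count: 14. Longest linear sequence: 11 steps (steps 1–9, 13 and 14, from 1). The D–E iodide 19 is made in three steps (10–12) and joins at step 13.

**Step 5 (key step).** Most likely failure: enolisation of the aryloxymalonate arms of 7 removes their electrophilicity, so the acylation stalls while 8 is consumed by self-condensation, or one arm annulates and the other does not. Fallback, from 7 back to 10, a stepwise version of the same two bonds: half-saponification of both malonate arms (KOH, 2 equiv, THF/H2O, 0 °C) would give the bis(malonic half ester) F1. Oxalyl chloride with catalytic DMF would give the bis(acid chloride) F2. MgCl2/Et3N-mediated C-acylation of 8 in MeCN would then deliver the open-chain adduct 9 as an isolated compound, with the C2–C3 bonds formed irreversibly under non-equilibrating conditions. NaOMe in MeOH would then only have to effect the intramolecular C5–C6 closure to 10.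

**Step 13.** Most likely failure: slow oxidative addition of the electron-rich aryl iodide, whose carbon–iodine bond sits between two benzyloxy groups, with protodeiodination of 19 and stalling after the first of the two etherifications. Fallback, from 15 and 19 back to 20, with the polarity reversed: 15 would be converted (Tf2O, pyridine) into the bis(triflate) F3. Iodide 19 would give, by iodine–magnesium exchange (i-PrMgCl·LiCl), borylation (B(OMe)3) and oxidation (H2O2, NaOH), the hindered phenol F4. A Pd-catalysed carbon–oxygen coupling (Pd(OAc)2, tBuXPhos, K3PO4, toluene, 100 °C) of F3 with F4 would then form the same ethers, with the hindered partner as the nucleophile and the unhindered ring C as the electrophile.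

**Step 7.** Most likely failure: insufficient discrimination between the para and the flanking hydroxyls, so silylation spreads over regioisomers, and the error is squared because two rings must react correctly. Fallback, from 12 back to 13, by selective deprotection in place of selective protection: exhaustive acetylation (Ac2O, pyridine) would give the hexaacetate F5. Lipase-mediated alcoholysis (Candida antarctica lipase B, n-BuOH, t-BuOMe), which removes the least hindered aryl acetates, would give the para-diol tetraacetate F6. Silylation (TIPSCl, imidazole) would give the bis-silyl tetraacetate F7, and ammonolysis of the acetates (NH3, MeOH, 0 °C) would return 13.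

**Step 3.** Most likely failure: the phenoxide formed in the first hydroxylation deactivates the second carbon–bromine bond, leading to protodebromination or intermolecular diaryl ether formation. Fallback, from 4 back to 5: Miyaura borylation (B2pin2, Pd(dppf)Cl2, KOAc, 1,4-dioxane, 90 °C) would give the bis(pinacol boronate) F8, which is oxidised (H2O2, NaOH, THF, 0 °C) to 5. The oxygen is then introduced in a separate, non-catalytic step.

**Step 12.** Most likely failure: over-iodination, because the second ring of 18 is as reactive as the first, which lowers the yield of 19 even with a deficit of NIS. Fallback, from 16 and 17 back to 19, by cross-coupling: 16 would be iodinated twice (NIS, 2.1 equiv) to 1,3,5-tris(benzyloxy)-2,4-diiodobenzene F9. Iodide 17 would be converted (i-PrMgCl·LiCl, B(OMe)3, aqueous acid) into [2,4,6-tris(benzyloxy)phenyl]boronic acid F10. A Suzuki–Miyaura coupling (Pd(OAc)2, SPhos, K3PO4, toluene/H2O, 90 °C) of F10 with an excess of F9 would give 19, with the second iodine already in place.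

**Step 14.** Most likely failure: incomplete cleavage of the last benzyl ethers as the material changes from lipophilic to highly polar, and air oxidation of the free polyphenol during isolation. Fallback, from 20 directly to 21: non-reductive debenzylation with BCl3 and pentamethylbenzene as cation scavenger (CH2Cl2, −78 °C), which passes through no new isolated compound.

## Further compounds

F1 | step 5 | 2,2'-{[5-(benzyloxy)-2-[3,5-bis(benzyloxy)phenoxy]-1,3-phenylene]bis(oxy)}bis(3-methoxy-3-oxopropanoic acid) | COC(=O)C(Oc1cc(OCc2ccccc2)cc(OC(C(=O)O)C(=O)OC)c1Oc1cc(OCc2ccccc2)cc(OCc2ccccc2)c1)C(=O)O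
F2 | step 5 | dimethyl 2,2'-{[5-(benzyloxy)-2-[3,5-bis(benzyloxy)phenoxy]-1,3-phenylene]bis(oxy)}bis(3-chloro-3-oxopropanoate) | COC(=O)C(Oc1cc(OCc2ccccc2)cc(OC(C(Cl)=O)C(=O)OC)c1Oc1cc(OCc2ccccc2)cc(OCc2ccccc2)c1)C(Cl)=O
F3 | step 13 | bis(trifluoromethanesulfonate) of 15 | O=S(=O)(Oc1cc(OCc2ccccc2)c(Oc2cc(OCc3ccccc3)cc(Oc3c(OCc4ccccc4)cc(OS(=O)(=O)C(F)(F)F)cc3OCc3ccccc3)c2Oc2cc(OCc3ccccc3)cc(OCc3ccccc3)c2)c(OCc2ccccc2)c1)C(F)(F)F
F4 | step 13 | 2,2',4,4',6,6'-hexakis(benzyloxy)-[1,1'-biphenyl]-3-ol | Oc1c(OCc2ccccc2)cc(OCc2ccccc2)c(-c2c(OCc3ccccc3)cc(OCc3ccccc3)cc2OCc2ccccc2)c1OCc1ccccc1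
F5 | step 7 | hexaacetate of 12 | CC(=O)Oc1cc(OC(C)=O)c(Oc2cc(OCc3ccccc3)cc(Oc3c(OC(C)=O)cc(OC(C)=O)cc3OC(C)=O)c2Oc2cc(OCc3ccccc3)cc(OCc3ccccc3)c2)c(OC(C)=O)c1
F6 | step 7 | tetraacetate of 12 with free C4 and C4' hydroxyls | Oc1cc(OC(C)=O)c(Oc2cc(OCc3ccccc3)cc(Oc3c(OC(C)=O)cc(O)cc3OC(C)=O)c2Oc2cc(OCc3ccccc3)cc(OCc3ccccc3)c2)c(OC(C)=O)c1
F7 | step 7 | tetraacetate of 13 | CC(C)[Si](C(C)C)(C(C)C)Oc1cc(OC(C)=O)c(Oc2cc(OCc3ccccc3)cc(Oc3c(OC(C)=O)cc(O[Si](C(C)C)(C(C)C)C(C)C)cc3OC(C)=O)c2Oc2cc(OCc3ccccc3)cc(OCc3ccccc3)c2)c(OC(C)=O)c1
F8 | step 3 | 2,2'-{5-(benzyloxy)-2-[3,5-bis(benzyloxy)phenoxy]-1,3-phenylene}bis(4,4,5,5-tetramethyl-1,3,2-dioxaborolane) | CC1(C)OB(OC1(C)C)c1cc(OCc2ccccc2)cc(B2OC(C)(C)C(C)(C)O2)c1Oc1cc(OCc2ccccc2)cc(OCc2ccccc2)c1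
F9 | step 12 | 1,3,5-tris(benzyloxy)-2,4-diiodobenzene | Ic1c(OCc2ccccc2)cc(OCc2ccccc2)c(I)c1OCc1ccccc1
F10 | step 12 | [2,4,6-tris(benzyloxy)phenyl]boronic acid | OB(O)c1c(OCc2ccccc2)cc(OCc2ccccc2)cc1OCc1ccccc1
F0 | step 14 | none | none
A1 | alternative 1 | 2-[3-(benzyloxy)-2,4,6-trimethoxyphenyl]-5-ethoxy-3-[(triisopropylsilyl)oxy]phenol | CCOc1cc(O)c(-c2c(OC)cc(OC)c(OCc3ccccc3)c2OC)c(O[Si](C(C)C)(C(C)C)C(C)C)c1
A2 | alternative 1 | {[3-(benzyloxy)-2,4,6-trimethoxyphenyl]ethynyloxy}triisopropylsilane (ring D siloxyalkyne) | COc1cc(OC)c(C#CO[Si](C(C)C)(C(C)C)C(C)C)c(OC)c1OCc1ccccc1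
A3 | alternative 1 | 3-ethoxycyclobut-2-en-1-one | CCOC1=CC(=O)C1
A4 | alternative 2 | hexadecamethyl ether of 21 with free hydroxyls at B5, E4 and E4' | COc1cc(OC)cc(Oc2c(Oc3c(OC)cc(Oc4c(OC)cc(OC)c(-c5c(OC)cc(O)cc5OC)c4OC)cc3OC)cc(O)cc2Oc2c(OC)cc(Oc3c(OC)cc(OC)c(-c4c(OC)cc(O)cc4OC)c3OC)cc2OC)c1
A5 | alternative 2 | B5,E4,E4'-trideoxy hexadecamethyl ether | COc1cc(OC)cc(Oc2c(Oc3c(OC)cc(Oc4c(OC)cc(OC)c(-c5c(OC)cccc5OC)c4OC)cc3OC)cccc2Oc2c(OC)cc(Oc3c(OC)cc(OC)c(-c4c(OC)cccc4OC)c3OC)cc2OC)c1
A6 | alternative 3 | ring A–B trimethoxy core bearing two 2,6-dihydroxy-4-[(triisopropylsilyl)oxy]phenoxy rings | COc1cc(OC)cc(Oc2c(Oc3c(O)cc(O[Si](C(C)C)(C(C)C)C(C)C)cc3O)cc(OC)cc2Oc2c(O)cc(O[Si](C(C)C)(C(C)C)C(C)C)cc2O)c1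
A7 | alternative 3 | ring A–B trimethoxy core bearing two 2,6-diformyl-4-[(triisopropylsilyl)oxy]phenoxy rings (tetraaldehyde) | COc1cc(OC)cc(Oc2c(Oc3c(C=O)cc(O[Si](C(C)C)(C(C)C)C(C)C)cc3C=O)cc(OC)cc2Oc2c(C=O)cc(O[Si](C(C)C)(C(C)C)C(C)C)cc2C=O)c1
A8 | alternative 3 | 2-fluoro-5-[(triisopropylsilyl)oxy]benzene-1,3-dicarbaldehyde | O=Cc1cc(O[Si](C(C)C)(C(C)C)C(C)C)cc(C=O)c1F
A9 | alternative 3 | 2-(3,5-dimethoxyphenoxy)-5-methoxybenzene-1,3-diol | COc1cc(OC)cc(Oc2c(O)cc(OC)cc2O)c1
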